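**Strategy.** Prostanoid numbering is used: ring C8–C12, C9 the carbonyl, C10 bearing bromine, C11 the enone β-CH, C12 the carbinol carbon. The ring is disconnected at C11–C12, the enone β-carbon and the carbinol carbon, two acceptor-type centres. The 2-bromoenone C9–C10(Br)=C11 is recognised as a rearranged 1-bromoalk-1-yn-3-one, and C12 enters as the C–H bond of an enantiopure secondary silyl ether. A cationic gold catalyst converts the acyclic bromoynone into a β-bromo gold vinylidene whose carbene carbon C11 inserts into C12–H. One operation closes the cyclopentenone, places bromine on C10 and creates the quaternary carbinol with retention. Aldol condensation at C8 completes the skeleton.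

Key step: step 6

Assumption: n-pentyllithium is taken as a stock reagent (it can otherwise be made from 1-chloropentane and lithium metal); C1 is the ester carbon of the target.

Step 1
Reactants: 1 ethyl (R)-4-chloro-3-hydroxybutanoate
Product: 2 ethyl (R)-3,4-epoxybutanoate
Conditions: Ag2O, 1,2-dimethoxyethane, 60 °C
Reagents that add atoms: none
Why: Silver-assisted intramolecular Williamson closure of the chlorohydrin under non-basic conditions should avoid opening to the 4-hydroxycrotonate, and the C3–O bond is not broken, so the configuration is kept.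

Step 2
Reactants: 2 ethyl (R)-3,4-epoxybutanoate
Product: 3 ethyl (3S,5Z)-3-hydroxyundec-5-enoate
Conditions: n-C5H11Li (2 equiv), CuBr·SMe2 (1 equiv), Et2O, −40 °C; HC≡CH (2 equiv), −50 to −25 °C; then 2, Et2O/THF, −40 to 0 °C; aq NH4Cl
Reagents that add atoms: lithium di[(Z)-hept-1-enyl]cuprate [Li+].CCCCC/C=C\[Cu-]/C=C\CCCCC, made in the flask from n-pentyllithium [Li]CCCCC and acetylene C#C
Why: Syn carbocupration of acetylene gives the Z-alkenyl cuprate, which opens the epoxide by SN2 attack at the terminal carbon with the ester tolerated; the carbinol centre is untouched and its descriptor changes from R to S only through the priority order.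

Step 3
Reactants: 3 ethyl (3S,5Z)-3-hydroxyundec-5-enoate
Product: 4 ethyl (3S,5Z)-3-[(tert-butyldimethylsilyl)oxy]undec-5-enoate
Conditions: TBSCl, imidazole, DMF, 23 °C
Reagents that add atoms: tert-butyldimethylsilyl chloride CC(C)(C)[Si](C)(C)Cl
Why: Standard silylation of a secondary alcohol; the ether blocks oxygen cyclisation onto the later ynone and makes the C12–H bond hydridic.

Step 4
Reactants: 4 ethyl (3S,5Z)-3-[(tert-butyldimethylsilyl)oxy]undec-5-enoate
Product: 5 (5S,7Z)-5-[(tert-butyldimethylsilyl)oxy]-1-(trimethylsilyl)tridec-7-en-1-yn-3-one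
Conditions: Me3SiC≡CH, n-BuLi, THF, −78 °C; BF3·OEt2; then 4, −78 °C; aq NH4Cl
Reagents that add atoms: (trimethylsilyl)acetylene C#C[Si](C)(C)C
Why: BF3-mediated acylation of a lithium acetylide by an ester should stop at the ynone because the tetrahedral adduct persists at −78 °C.

Step 5
Reactants: 5 (5S,7Z)-5-[(tert-butyldimethylsilyl)oxy]-1-(trimethylsilyl)tridec-7-en-1-yn-3-one
Product: 6 (5S,7Z)-1-bromo-5-[(tert-butyldimethylsilyl)oxy]tridec-7-en-1-yn-3-one
Conditions: NBS, AgNO3 (10 mol %), acetone, 23 °C, dark
Reagents that add atoms: N-bromosuccinimide O=C1CCC(=O)N1Br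
Why: Silver-catalysed desilylative bromination of the alkynylsilane proceeds through a silver acetylide and should leave the isolated Z-alkene alone in the dark.

Step 6
Reactants: 6 (5S,7Z)-1-bromo-5-[(tert-butyldimethylsilyl)oxy]tridec-7-en-1-yn-3-one
Product: 7 (4S)-2-bromo-4-[(tert-butyldimethylsilyl)oxy]-4-[(2Z)-oct-2-en-1-yl]cyclopent-2-en-1-one
Conditions: BrettPhosAuNTf2 (5 mol %), 4 Å molecular sieves, ClCH2CH2Cl, 60 °C
Reagents that add atoms: none
Why: The cationic monovalent gold centre activates the bromoalkyne of 6, bromine shifts from C11 to C10, and the resulting β-bromo gold vinylidene inserts its carbene carbon C11 into the C12–H bond, which forms the C11–C12 bond, places the hydrogen on C11 and releases the catalyst. The closest known reaction type is the gold-catalysed cycloisomerisation of 1-bromoalk-1-yn-3-ones to 2-bromocyclopent-2-enones by gold vinylidene C–H insertion, the low-temperature counterpart of the thermal α-alkynone cyclisation. The five-membered ring C8–C12 closes in a 1,5 C–H insertion mode in which both former alkyne carbons end inside the ring. The only stereocentre, C12, is controlled by the substrate: insertion should occur with retention at the C–H carbon, so the (S)-silyl ether of 6 gives the spatial arrangement of the target (7 is S and the target R only through the priority order). The step needs C–H insertion to win over attack of the ether oxygen or of water on the activated alkyne and over reaction at the allylic C13–H or the Z-alkene. This is secured by the hydridic tertiary α-silyloxy C–H bond at the favoured 1,5 distance, the bulky and weakly nucleophilic silyloxy group, the bulky biaryl phosphine and dry non-coordinating conditions.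

Step 7
Reactants: 8 methyl hex-5-enoate; 9 (E)-but-2-enal
Product: 10 methyl (5E)-7-oxohept-5-enoate
Conditions: second-generation Hoveyda–Grubbs catalyst, (H2IMes)Cl2Ru(=CH-C6H4-2-OiPr) (2 mol %), 9 (5 equiv), CH2Cl2, 40 °C
Reagents that add atoms: none
Why: Olefin cross-metathesis of a terminal alkene with an enal partner should give the E-enal under thermodynamic control with loss of propene.

Step 8
Reactants: 7 (4S)-2-bromo-4-[(tert-butyldimethylsilyl)oxy]-4-[(2Z)-oct-2-en-1-yl]cyclopent-2-en-1-one; 10 methyl (5E)-7-oxohept-5-enoate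
Product: 13 methyl (5E,7S)-7-[(1S,5S)-3-bromo-5-[(tert-butyldimethylsilyl)oxy]-5-[(2Z)-oct-2-en-1-yl]-2-oxocyclopent-3-en-1-yl]-7-hydroxyhept-5-enoate (syn aldol), via lithium dienolate 11 (not isolated), via zirconium dienolate 12 (not isolated)
Conditions: LiN(iPr)2, THF, −78 °C; Cp2ZrCl2, −78 to −50 °C; then 10, −78 °C; aq NH4Cl
Reagents that add atoms: none
Why: Zirconium enolate aldol addition: the base removes the only enolisable proton (C8–H) and the zirconium dienolate adds 1,2 to the enal with syn selectivity whatever the enolate geometry, which sets C7 and C8 syn to each other (the C8 epimer relative to C12, drawn with the new bond anti to the silyloxy group, is of no consequence because both converge in step 9).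

Step 9
Reactants: 13 methyl (5E,7S)-7-[(1S,5S)-3-bromo-5-[(tert-butyldimethylsilyl)oxy]-5-[(2Z)-oct-2-en-1-yl]-2-oxocyclopent-3-en-1-yl]-7-hydroxyhept-5-enoate
Product: 15 methyl (5E,7Z)-7-[(5R)-3-bromo-5-[(tert-butyldimethylsilyl)oxy]-5-[(2Z)-oct-2-en-1-yl]-2-oxocyclopent-3-en-1-ylidene]hept-5-enoate, via isourea 14 (not isolated)
Conditions: DCC, CuCl (20 mol %), toluene, 40 °C
Reagents that add atoms: none
Why: Carbodiimide/CuCl dehydration of an aldol is a stereospecific syn elimination through the O-alkylisourea; in the syn aldol the C8–H and C7–O bonds eclipse only when C6 lies on the side of the C9 carbonyl, which should give the 7Z alkene and leave the 5E alkene untouched.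

Step 10
Reactants: 15 methyl (5E,7Z)-7-[(5R)-3-bromo-5-[(tert-butyldimethylsilyl)oxy]-5-[(2Z)-oct-2-en-1-yl]-2-oxocyclopent-3-en-1-ylidene]hept-5-enoate
Product: 16 methyl (5E,7Z)-7-[(5R)-3-bromo-5-hydroxy-5-[(2Z)-oct-2-en-1-yl]-2-oxocyclopent-3-en-1-ylidene]hept-5-enoate (the target bromoclavulone)
Conditions: aq HF (48 %), MeCN, 0 to 23 °C
Reagents that add atoms: none
Why: Fluoride-driven cleavage of the tertiary silyl ether under acidic conditions spares the base-sensitive cross-conjugated dienone, and the carbinol should not ionise because the cation would be a cyclopentadienone-type cation.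

**Compound list**

1 | ethyl (R)-4-chloro-3-hydroxybutanoate | CCOC(=O)C[C@@H](O)CCl | starting material
2 | ethyl (R)-3,4-epoxybutanoate | CCOC(=O)C[C@@H]1CO1 | intermediate
3 | ethyl (3S,5Z)-3-hydroxyundec-5-enoate | CCOC(=O)C[C@@H](O)C/C=C\CCCCC | intermediate
4 | ethyl (3S,5Z)-3-[(tert-butyldimethylsilyl)oxy]undec-5-enoate | CCOC(=O)C[C@@H](O[Si](C)(C)C(C)(C)C)C/C=C\CCCCC | intermediate
5 | (5S,7Z)-5-[(tert-butyldimethylsilyl)oxy]-1-(trimethylsilyl)tridec-7-en-1-yn-3-one | C[Si](C)(C)C#CC(=O)C[C@@H](O[Si](C)(C)C(C)(C)C)C/C=C\CCCCC | intermediate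
6 | (5S,7Z)-1-bromo-5-[(tert-butyldimethylsilyl)oxy]tridec-7-en-1-yn-3-one | BrC#CC(=O)C[C@@H](O[Si](C)(C)C(C)(C)C)C/C=C\CCCCC | intermediate
7 | (4S)-2-bromo-4-[(tert-butyldimethylsilyl)oxy]-4-[(2Z)-oct-2-en-1-yl]cyclopent-2-en-1-one | CCCCC/C=C\C[C@@]1(O[Si](C)(C)C(C)(C)C)C=C(Br)C(=O)C1 | intermediate
8 | methyl hex-5-enoate | C=CCCCC(=O)OC | starting material
9 | (E)-but-2-enal (crotonaldehyde) | C/C=C/C=O | starting material
10 | methyl (5E)-7-oxohept-5-enoate | COC(=O)CCC/C=C/C=O | intermediate
11 | lithium dienolate of 7 (deprotonated at C8) | CCCCC/C=C\C[C@@]1(O[Si](C)(C)C(C)(C)C)C=C(Br)C(O[Li])=C1 | intermediate (not isolated)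
12 | chlorobis(cyclopentadienyl)zirconium dienolate of 7 | CCCCC/C=C\C[C@@]1(O[Si](C)(C)C(C)(C)C)C=C(Br)C(O[Zr](Cl)(C2C=CC=C2)C2C=CC=C2)=C1 | intermediate (not isolated)
13 | methyl (5E,7S)-7-[(1S,5S)-3-bromo-5-[(tert-butyldimethylsilyl)oxy]-5-[(2Z)-oct-2-en-1-yl]-2-oxocyclopent-3-en-1-yl]-7-hydroxyhept-5-enoate (syn aldol) | COC(=O)CCC/C=C/[C@H](O)[C@@H]1C(=O)C(Br)=C[C@]1(O[Si](C)(C)C(C)(C)C)C/C=C\CCCCC | intermediate
14 | O-alkyl-N,N′-dicyclohexylisourea of 13 (at the C7 oxygen) | COC(=O)CCC/C=C/[C@H](OC(=NC2CCCCC2)NC3CCCCC3)[C@@H]1C(=O)C(Br)=C[C@]1(O[Si](C)(C)C(C)(C)C)C/C=C\CCCCC | intermediate (not isolated)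
15 | methyl (5E,7Z)-7-[(5R)-3-bromo-5-[(tert-butyldimethylsilyl)oxy]-5-[(2Z)-oct-2-en-1-yl]-2-oxocyclopent-3-en-1-ylidene]hept-5-enoate | CCCCC/C=C\C[C@@]1(O[Si](C)(C)C(C)(C)C)C=C(Br)C(=O)/C1=C\C=C\CCCC(=O)OC | intermediate
16 | methyl (5E,7Z)-7-[(5R)-3-bromo-5-hydroxy-5-[(2Z)-oct-2-en-1-yl]-2-oxocyclopent-3-en-1-ylidene]hept-5-enoate | CCCCC/C=C\C[C@@]1(O)C=C(Br)C(=O)/C1=C\C=C\CCCC(=O)OC | target

**Step count.** Total: 10 steps. Longest linear sequence: 9 steps (steps 1–6 and 8–10).

**Steps most likely to fail**

Step 6. The silyl ether oxygen or adventitious water may add to the gold-activated bromoalkyne before the vinylidene forms, or the insertion may run stepwise through hydride transfer and lose configuration at C12. The fallback keeps the same ring closure but is thermal and metal-free; it sets out from 5 and comes back at 7. The alkynylsilane of 5 is cleaved with Na2B4O7 in MeOH/H2O to give the terminal ynone (5S,7Z)-5-[(tert-butyldimethylsilyl)oxy]tridec-7-en-1-yn-3-one F1. Flash vacuum thermolysis of it (quartz tube, about 620 °C, 0.01 mbar) is the α-alkynone cyclisation: a 1,2-hydrogen shift gives an alkylidene carbene that inserts into C12–H with retention. This should give (4S)-4-[(tert-butyldimethylsilyl)oxy]-4-[(2Z)-oct-2-en-1-yl]cyclopent-2-en-1-one F2. Bromine is then introduced without electrophilic bromine, which would attack the Z-alkene. Nucleophilic epoxidation (H2O2, NaOH, MeOH, 0 °C) should give the 2,3-epoxide of the enone, trans to the silyloxy group, F3. HBr (48 % aq, THF, 0 °C) opens it at the α-carbon and the β-hydroxy ketone loses water, which leads back to 7.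

Step 9 (together with the syn selectivity of step 8 that feeds it). The elimination may run through the enolate instead of the concerted syn pathway, or the aldol may arrive as a syn/anti mixture; either erodes the 7Z/7E ratio. The fallback corrects the geometry afterwards instead of controlling it; it sets out from 13 and comes back at 15. From 13 in any diastereomer ratio, MsCl/Et3N gives the C7 mesylate of 13 F4, and DBU eliminates it to a mixture of 15 and its 7E isomer, methyl (5E,7E)-7-[(5R)-3-bromo-5-[(tert-butyldimethylsilyl)oxy]-5-[(2Z)-oct-2-en-1-yl]-2-oxocyclopent-3-en-1-ylidene]hept-5-enoate F5. The isomers are separated on silica. The 7E isomer is irradiated (350 nm, benzene, 10 °C) to the photostationary 7E/7Z mixture and recycled, which returns the material to 15.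

Step 2. The cuprate may act as a base and open the β,γ-epoxy ester to ethyl 4-hydroxybut-2-enoate, or pentyl may be transferred in place of heptenyl if carbocupration is incomplete. The fallback uses a Lewis acidic, non-basic nucleophile; it sets out from 2 and comes back at 3. Diethyl(hept-1-ynyl)alane (hept-1-yne, n-BuLi, Et2AlCl, toluene, 0 °C) opens the epoxide at the terminal carbon to give ethyl (3S)-3-hydroxyundec-5-ynoate F6. Semi-hydrogenation (H2, Pd/CaCO3 poisoned with Pb(OAc)2, quinoline, EtOAc) should then give 3.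

**Further compounds**

F1 | step 6 | (5S,7Z)-5-[(tert-butyldimethylsilyl)oxy]tridec-7-en-1-yn-3-one | C#CC(=O)C[C@@H](O[Si](C)(C)C(C)(C)C)C/C=C\CCCCC
F2 | step 6 | (4S)-4-[(tert-butyldimethylsilyl)oxy]-4-[(2Z)-oct-2-en-1-yl]cyclopent-2-en-1-one | CCCCC/C=C\C[C@@]1(O[Si](C)(C)C(C)(C)C)C=CC(=O)C1
F3 | step 6 | 2,3-epoxide of the enone F2, trans to the silyloxy group | CCCCC/C=C\C[C@@]1(O[Si](C)(C)C(C)(C)C)[C@H]2O[C@H]2C(=O)C1
F4 | step 9 | C7 mesylate of 13 | COC(=O)CCC/C=C/[C@H](OS(C)(=O)=O)[C@@H]1C(=O)C(Br)=C[C@]1(O[Si](C)(C)C(C)(C)C)C/C=C\CCCCC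
F5 | step 9 | methyl (5E,7E)-7-[(5R)-3-bromo-5-[(tert-butyldimethylsilyl)oxy]-5-[(2Z)-oct-2-en-1-yl]-2-oxocyclopent-3-en-1-ylidene]hept-5-enoate | CCCCC/C=C\C[C@@]1(O[Si](C)(C)C(C)(C)C)C=C(Br)C(=O)/C1=C/C=C/CCCC(=O)OC
F6 | step 2 | ethyl (3S)-3-hydroxyundec-5-ynoate | CCOC(=O)C[C@@H](O)CC#CCCCCC
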